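Assumption (chemistry): the target is formulated as the open 1,2-diketone. Its ring-chain tautomer, the cyclic hemiketal 18, is taken to open spontaneously once both phenols are free, because the open form gains two phenol-to-carbonyl hydrogen bonds.

## Structural features

Licoagrodione is an unsymmetrical benzil: two benzene rings joined by a two-carbon chain in which both carbons are ketones (Ca on ring A, Cb on ring B). Ring A is a 2-hydroxy-4-methoxyphenyl group. Ring B is a 2,4-dihydroxyphenyl group with a 3-methylbut-2-enyl (prenyl) chain at C3, held between its two hydroxyls, so ring B is contiguously 1,2,3,4-tetrasubstituted. There is no stereocentre and no stereogenic double bond, so no stereocentres stand next to each other and nothing of that kind has to be controlled. The fragile elements are three: the prenyl olefin (acid closes it onto either flanking phenol as a 2,2-dimethylchroman, and electrophilic oxidants and hydrogenation attack it), the vicinal diketone (rearranged or cleaved by hydroxide and peroxide), and the electron-rich free phenols. The real difficulty is to join two different, highly oxygenated aryl groups through a carbon pair at the diketone oxidation level, with one of four phenolic oxygens methylated, while the prenyl group survives bond formation and final unmasking. The feature used is that the C2 hydroxyl of ring B can add to the Ca carbonyl and close a five-membered ring, a 2-aryl-2-hydroxybenzofuran-3(2H)-one in which Cb is the ring ketone C3 and Ca is C2. Read backwards, the target is the open tautomer of a coumaranone whose C2 needs only ring A and one oxygen, and the coumaranone enolate can accept both.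

## Logic of the disconnections

19 to 17 (through 18). No carbon-carbon bond is cut. The ring B C2 oxygen is joined on paper to Ca, and the ring A C2 oxygen and ring B C4 oxygen are capped as methoxymethyl (MOM) acetals. This hides the base-sensitive diketone and two phenols at once and reduces the end game to an acetal hydrolysis. The forward step must cleave two aryl acetals with acid mild enough to leave the prenyl olefin untouched, in a medium that cannot trap the hemiketal.

17 to 15. The Ca-OH bond is cut. Without that oxygen, Ca is the enolisable C2 of a ketone, and the oxygen can be returned from air through the enolate. One oxidation level and the only hetero-substituted quaternary carbon are removed. The forward step needs an oxidant that takes the enolate and ignores the trisubstituted olefin, and the hydroperoxide 16 must be reduced before it fragments.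

15 to 12 and 14. The bond between Ca and ring A C1 is cut. It is the only carbon-carbon bond joining the two aromatic halves, so the cut is convergent and leaves a bicyclic ketone and a simple aryl bromide. The forward step is a palladium-catalysed enolate arylation that must stop after one aryl group, go to carbon and not oxygen, and accept an ortho-alkoxy, electron-rich bromide. MOM is kept on both partners because it survives alkoxide base and is small in the ortho position. Silyl ethers would not survive the base, benzyl ethers would need a hydrogenolysis that saturates the prenyl group, and allyl ethers would ionise on zerovalent palladium.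

14 to 13. One O-CH2 bond is cut. The gain is a commercial bromophenol that already has the methyl ether and the bromine in the right places. The forward step is a plain phenol protection.

12 to 11 to 9 (through 10). The MOM O-CH2 bond on the C6 oxygen is cut first, then the ring O1-C2 bond, then the two acetals of 9 are added back. This opens the heterocycle to an aryl chloromethyl ketone in which only the oxygen ortho to the ketone can reach the CH2Cl carbon. The forward sequence demands acetal cleavage without prenyl cyclisation, a 5-exo-tet ring closure, and re-protection of the single remaining phenol. Acetal cleavage and ring closure are run in one flask to save a step.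

9 to 5 and 6. The bond between ring B C1 and Cb is cut. The Weinreb amide 6 delivers both chain carbons with the chlorine in place, and the aryl anion comes from ortho-lithiation directed by an acetal oxygen. The demand is ring lithiation in preference to deprotonation of the benzylic, allylic CH2 of the prenyl group, and acylation without over-addition.

5 to 2 and 3. The bond between ring B C3 and the prenyl CH2 is cut. The position between the two acetal oxygens is the most acidic site of 2, so the prenyl group is placed with complete regiocontrol. The demand is substitution at the primary carbon of 3 without allylic transposition.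

2 to 1. Two O-CH2 bonds are cut. The symmetric diol 1 is reached, and the same acetal groups serve as directing groups in both lithiations.

## Other disconnections considered

Alternative 1: The cut runs through ring B itself, at bonds C1-C2 and C5-C6, leaving a four-carbon doubly oxygenated diene and the two alkyne carbons of an ynone. Forward, the keto ester A1 (an acetoacetate C-alkylated with 3) would be silylated twice to the diene A2. A2 would be heated with the terminal ynone A3, in which the future Ca is a silyl-protected carbinol on MOM-protected ring A. The cycloadduct would lose methanol and its trimethylsilyl groups, so the key product A4 carries ring B complete with both phenols free.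
- In favour: the acyl, hydroxyl, prenyl, hydroxyl order around ring B follows from the polarity match of the diene terminus and the ynone β-carbon. Ring B never carries a protecting group and no aryl metalation is run beside the prenyl chain. On these points the alternative is better than the chosen plan, which needs a deprotection and a re-protection on ring B. It is also metal-free.
- Against: A2 is a tetrasubstituted, moisture-sensitive ketene acetal with a substituent on an inner diene carbon, so the s-cis conformer is strained and open-chain conjugate addition or hydrolysis may compete. A3 is an enolisable α-silyloxy ynone needing about five steps of its own. A4 is one oxidation level short at Ca, so desilylation, carbinol oxidation beside two free phenols and an acid step still follow.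
- Comparison: both plans are free of stereochemical demands and are equal there. A thermal cycloaddition of a hindered diene is judged less predictable than an enolate arylation of a well-studied class. The count is estimated at about twelve operations against nine.

Alternative 2: The cut is the bond between Cb and ring B C1, made while ring B is still a cyclohexane-1,3-dione. The dione A5 (cyclohexane-1,3-dione C-alkylated with 3) would be converted into the vinylogous ester A6. Its kinetic lithium enolate, formed at C6 with LiN(iPr)2, would be C-acylated by the imidazolide A7 of the ring A mandelic acid (carbinol silylated, phenol as MOM ether) to give A8. Dehydrogenation of the carbocycle, desilylation, oxidation at Ca and acid deprotection would finish the synthesis.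
- In favour: the prenyl group lies between the two ring oxygens by construction, the feedstock is cheap, and no directed lithiation is needed. On regiochemical certainty for ring B and on raw-material cost the alternative is better. Enolate acylation is at least the equal of enolate arylation in precedent.
- Against: aromatisation must be done in the presence of the prenyl olefin and its doubly activated CH2, which quinone oxidants, selenium electrophiles and palladium-mediated dehydrogenation can all attack. C- versus O-acylation and proton transfer from the acidic product to unreacted enolate cost material. A7 is enolisable and needs four or five steps.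
- Comparison: two separate redox corrections (ring dehydrogenation and carbinol oxidation) stand against the single oxygenation of the chosen plan. The count is estimated at about thirteen operations.

Alternative 3: Ring A is the ring that is built, by cutting its bonds C1-C2 and C5-C6. The diene A9 would add to the terminal ynone A10, whose ketone becomes Ca and whose silyl-protected carbinol carbon, Cb, carries the fully protected prenylated ring B. After loss of methanol the key product A11 has the C4 methoxy group in place and the C2 phenol free.
- In favour: A9 is a reactive, well-behaved diene of a class whose additions to ynones are a standard entry to 2-hydroxy-4-methoxyaryl ketones. The methyl ether and phenol of ring A are differentiated by the diene itself without a protecting group, and no transition metal is used. On these points the alternative is the equal or the better of the chosen plan.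
- Against: ring A is the easy ring, available in one step from 13. All the difficulties of ring B remain (two lithiations beside the prenyl group, acid-labile acetals next to the olefin). A multi-step chain extension of 5 to the sensitive ynone A10 is added, and Cb arrives at the carbinol level, so desilylation and oxidation are still required.
- Comparison: the key step is sound, but the ring construction is spent where it is least needed. The count is estimated at about fourteen operations against nine.

Key step: step 7

## Route

Step 1
Reactants: 1 resorcinol
Product: 2 1,3-bis(methoxymethoxy)benzene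
Conditions: NaH (2.4 equiv), DMF, 0 °C; MOMCl (2.4 equiv), 0 °C → rt
Reagents that add atoms: chloromethyl methyl ether (MOMCl), COCCl
Why: Williamson-type O-alkylation of the bis-phenoxide by a reactive α-chloro ether; the two acetals are stable to organolithium and alkoxide bases and direct the lithiations of steps 2 and 3.

Step 2
Reactants: 2 1,3-bis(methoxymethoxy)benzene; 3 prenyl bromide (1-bromo-3-methylbut-2-ene)
Product: 5 1,3-bis(methoxymethoxy)-2-(3-methylbut-2-enyl)benzene, via aryllithium 4 (not isolated)
Conditions: n-BuLi (1.1 equiv), THF, 0 °C → rt; CuI (10 mol %), then 3, −40 °C → rt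
Reagents that add atoms: none
Why: Directed ortho-metalation removes the C2 hydrogen between the two coordinating acetal oxygens, the most acidic ring position. Copper-catalysed allylic substitution at the primary carbon of 3 then gives the linear prenyl isomer and not the transposed 1,1-dimethylallyl one.

Step 3
Reactants: 5 1,3-bis(methoxymethoxy)-2-(3-methylbut-2-enyl)benzene; 6 2-chloro-N-methoxy-N-methylacetamide
Product: 9 2-chloro-1-[2,4-bis(methoxymethoxy)-3-(3-methylbut-2-enyl)phenyl]ethanone, via aryllithium 7 (not isolated), via lithium hemiaminal adduct 8 (not isolated)
Conditions: n-BuLi (1.2 equiv), TMEDA, THF, −20 → 0 °C; transfer into 6 (1.3 equiv), THF, −78 → −20 °C; aq. NH4Cl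
Reagents that add atoms: none
Why: A second directed ortho-metalation takes C4 (C4 and C6 are equivalent and C2 is blocked). Weinreb amide acylation stops at the chelated tetrahedral adduct 8, which releases the chloromethyl ketone only on quench, so neither over-addition nor chloride displacement is expected.

Step 4
Reactants: 9 2-chloro-1-[2,4-bis(methoxymethoxy)-3-(3-methylbut-2-enyl)phenyl]ethanone
Product: 11 6-hydroxy-7-(3-methylbut-2-enyl)benzofuran-3(2H)-one, via dihydroxy chloroketone 10 (not isolated)
Conditions: HCl (1 M in MeOH, 2 equiv), 40 °C; then NaOAc (5 equiv), MeOH, reflux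
Reagents that add atoms: none
Why: Acid-catalysed transacetalisation to methanol removes both MOM groups; after buffering, the phenoxide ortho to the ketone displaces chloride in a 5-exo-tet intramolecular Williamson etherification, the classical coumaranone closure. Only that oxygen can reach the CH2Cl carbon, and dilute acid at 40 °C is milder than what is needed to protonate the prenyl olefin.

Step 5
Reactants: 11 6-hydroxy-7-(3-methylbut-2-enyl)benzofuran-3(2H)-one
Product: 12 6-(methoxymethoxy)-7-(3-methylbut-2-enyl)benzofuran-3(2H)-one
Conditions: MOMCl (1.1 equiv), iPr2NEt (1.5 equiv), CH2Cl2, 0 °C → rt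
Reagents that add atoms: chloromethyl methyl ether (MOMCl), COCCl
Why: O-alkylation of the only phenol, a vinylogous acid para to the ketone that an amine base ionises without enolising C2. The hard electrophile reacts at oxygen, and the acetal now matches the protecting group of the coupling partner.

Step 6
Reactants: 13 2-bromo-5-methoxyphenol
Product: 14 1-bromo-4-methoxy-2-(methoxymethoxy)benzene
Conditions: NaH (1.2 equiv), DMF, 0 °C; MOMCl (1.2 equiv), 0 °C → rt
Reagents that add atoms: chloromethyl methyl ether (MOMCl), COCCl
Why: Williamson-type protection of the free phenol, which would otherwise consume base and bind palladium in step 7; the acetal is small enough to be tolerated ortho to the reacting C-Br bond.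

Step 7
Reactants: 12 6-(methoxymethoxy)-7-(3-methylbut-2-enyl)benzofuran-3(2H)-one; 14 1-bromo-4-methoxy-2-(methoxymethoxy)benzene
Product: 15 2-[4-methoxy-2-(methoxymethoxy)phenyl]-6-(methoxymethoxy)-7-(3-methylbut-2-enyl)benzofuran-3(2H)-one (racemic)
Conditions: Pd(OAc)2 (5 mol %), XPhos (10 mol %), NaOtBu (2.5 equiv), toluene/THF, 70 °C, Ar, slow addition of 12; degassed aq. NH4Cl
Reagents that add atoms: none
Why: Palladium-catalysed α-arylation of a ketone enolate (Buchwald-Hartwig-Miura type): Pd(OAc)2 is reduced in the flask to zerovalent palladium, which, carried by the bulky dialkylbiarylphosphine, inserts into the C-Br bond of 14. NaOtBu converts 12 completely into its sodium enolate, the enolate displaces bromide on divalent palladium, and reductive elimination from the C-bound enolate forms the single new skeletal bond, from C2 of the coumaranone (Ca) to C1 of ring A. The closest known reaction type is the arylation of cyclic aryl ketones such as indanones, tetralones and chroman-4-ones with aryl bromides under the same ligand class; the ring oxygen here only makes the C2 hydrogens more acidic. No ring is closed. C2 becomes a stereocentre, but it is formed racemic under no control and none is needed, since it stays enolisable, is oxygenated in step 8 and vanishes when the hemiketal opens in step 9. Monoarylation is secured because the product, more acidic than 12, rests as a delocalised aromatic 3-oxidobenzofuran (hence more than two equivalents of base) whose hindered tertiary carbon, the ortho-MOM ether of 14 and the large ligand together disfavour a second coupling. C- over O-arylation follows from the preference of bulky monophosphine palladium enolates for carbon-bound reductive elimination, and self-aldol condensation of 12 is held back by slow addition to excess base so that no neutral ketone accumulates. The MOM acetals are inert to alkoxide, the trisubstituted prenyl olefin is a poor Heck acceptor, and quenching under argon keeps the air-sensitive product enolate from oxidising prematurely.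

Step 8
Reactants: 15 2-[4-methoxy-2-(methoxymethoxy)phenyl]-6-(methoxymethoxy)-7-(3-methylbut-2-enyl)benzofuran-3(2H)-one
Product: 17 2-hydroxy-2-[4-methoxy-2-(methoxymethoxy)phenyl]-6-(methoxymethoxy)-7-(3-methylbut-2-enyl)benzofuran-3(2H)-one (racemic), via C2 hydroperoxide 16 (not isolated)
Conditions: air (1 atm), Cs2CO3 (20 mol %), P(OEt)3 (2 equiv), DMSO, rt, dark
Reagents that add atoms: dioxygen, O=O
Why: Base-mediated autoxidation of a ketone enolate with phosphite reduction in the same flask (α-hydroxylation with O2 and P(OEt)3): the 3-oxidobenzofuran enolate takes up oxygen at C2, and P(OEt)3 reduces hydroperoxide 16 to the tertiary alcohol before it can fragment. C2 is the only enolisable carbon and the prenyl olefin does not react with ground-state oxygen in the dark. The new quaternary centre is racemic and is lost on ring opening.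

Step 9
Reactants: 17 2-hydroxy-2-[4-methoxy-2-(methoxymethoxy)phenyl]-6-(methoxymethoxy)-7-(3-methylbut-2-enyl)benzofuran-3(2H)-one
Product: 19 licoagrodione [1-(2,4-dihydroxy-3-(3-methylbut-2-enyl)phenyl)-2-(2-hydroxy-4-methoxyphenyl)ethane-1,2-dione], via triol hemiketal 18 (not isolated)
Conditions: 3 M aq. HCl, THF, 45 °C, monitored and stopped at full conversion
Reagents that add atoms: none
Why: Specific-acid hydrolysis of two aryl methoxymethyl acetals, run in a non-alcoholic cosolvent so that the hemiketal cannot be trapped as a mixed ketal. The freed hemiketal 18 opens by ring-chain tautomerism to the doubly hydrogen-bonded diketone. Dilute aqueous acid at 45 °C is the usual window for MOM removal from prenylated phenols.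

## Compound list

1 | resorcinol (benzene-1,3-diol) | Oc1cccc(O)c1 | starting material
2 | 1,3-bis(methoxymethoxy)benzene | COCOc1cccc(OCOC)c1 | intermediate
3 | prenyl bromide (1-bromo-3-methylbut-2-ene) | CC(C)=CCBr | starting material
4 | [2,6-bis(methoxymethoxy)phenyl]lithium | [Li]c1c(OCOC)cccc1OCOC | intermediate (not isolated)
5 | 1,3-bis(methoxymethoxy)-2-(3-methylbut-2-enyl)benzene | COCOc1cccc(OCOC)c1CC=C(C)C | intermediate
6 | 2-chloro-N-methoxy-N-methylacetamide | CON(C)C(=O)CCl | starting material
7 | [2,4-bis(methoxymethoxy)-3-(3-methylbut-2-enyl)phenyl]lithium | [Li]c1ccc(OCOC)c(CC=C(C)C)c1OCOC | intermediate (not isolated)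
8 | lithium 1-[2,4-bis(methoxymethoxy)-3-(3-methylbut-2-enyl)phenyl]-2-chloro-1-[methoxy(methyl)amino]ethanolate (racemic) | [Li]OC(CCl)(N(C)OC)c1ccc(OCOC)c(CC=C(C)C)c1OCOC | intermediate (not isolated)
9 | 2-chloro-1-[2,4-bis(methoxymethoxy)-3-(3-methylbut-2-enyl)phenyl]ethanone | O=C(CCl)c1ccc(OCOC)c(CC=C(C)C)c1OCOC | intermediate
10 | 2-chloro-1-[2,4-dihydroxy-3-(3-methylbut-2-enyl)phenyl]ethanone | O=C(CCl)c1ccc(O)c(CC=C(C)C)c1O | intermediate (not isolated)
11 | 6-hydroxy-7-(3-methylbut-2-enyl)benzofuran-3(2H)-one | O=C1COc2c1ccc(O)c2CC=C(C)C | intermediate
12 | 6-(methoxymethoxy)-7-(3-methylbut-2-enyl)benzofuran-3(2H)-one | O=C1COc2c1ccc(OCOC)c2CC=C(C)C | intermediate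
13 | 2-bromo-5-methoxyphenol | COc1ccc(Br)c(O)c1 | starting material
14 | 1-bromo-4-methoxy-2-(methoxymethoxy)benzene | COCOc1cc(OC)ccc1Br | intermediate
15 | 2-[4-methoxy-2-(methoxymethoxy)phenyl]-6-(methoxymethoxy)-7-(3-methylbut-2-enyl)benzofuran-3(2H)-one (racemic) | O=C1c2ccc(OCOC)c(CC=C(C)C)c2OC1c1ccc(OC)cc1OCOC | intermediate
16 | 2-hydroperoxy-2-[4-methoxy-2-(methoxymethoxy)phenyl]-6-(methoxymethoxy)-7-(3-methylbut-2-enyl)benzofuran-3(2H)-one (racemic) | O=C1c2ccc(OCOC)c(CC=C(C)C)c2OC1(OO)c1ccc(OC)cc1OCOC | intermediate (not isolated)
17 | 2-hydroxy-2-[4-methoxy-2-(methoxymethoxy)phenyl]-6-(methoxymethoxy)-7-(3-methylbut-2-enyl)benzofuran-3(2H)-one (racemic) | O=C1c2ccc(OCOC)c(CC=C(C)C)c2OC1(O)c1ccc(OC)cc1OCOC | intermediate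
18 | 2,6-dihydroxy-2-(2-hydroxy-4-methoxyphenyl)-7-(3-methylbut-2-enyl)benzofuran-3(2H)-one (racemic) | O=C1c2ccc(O)c(CC=C(C)C)c2OC1(O)c1ccc(OC)cc1O | intermediate (not isolated)
19 | licoagrodione, 1-[2,4-dihydroxy-3-(3-methylbut-2-enyl)phenyl]-2-(2-hydroxy-4-methoxyphenyl)ethane-1,2-dione (no stereocentre) | COc1ccc(C(=O)C(=O)c2ccc(O)c(CC=C(C)C)c2O)c(O)c1 | target

## Step count and least certain steps

Total step count: 9. Longest linear sequence: 8 (steps 1 to 5, 7, 8 and 9, from 1); step 6 is a one-step branch.

**Step 7 (key step).**
- What may go wrong: base-induced self-condensation of the coumaranone (enolate adding to un-ionised ketone) outrunning a slow transmetalation onto the hindered, electron-rich aryl palladium bromide, and premature autoxidation of the product enolate.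
- Fallback (polar addition in place of cross-coupling, forming the same Ca to ring A bond): it sets out from 9 and 14 and comes back at 19. 9 would be oxidised under Kornblum conditions (DMSO, NaHCO3, NaI cat., 60 °C) to [2,4-bis(methoxymethoxy)-3-(3-methylbut-2-enyl)phenyl]glyoxal F1. 14 would be converted with Mg turnings in THF into [4-methoxy-2-(methoxymethoxy)phenyl]magnesium bromide F2. At −78 °C F2 should add to the aldehyde carbon of F1, which is far more electrophilic than the hindered aryl ketone, to give the benzoin 1-[2,4-bis(methoxymethoxy)-3-(3-methylbut-2-enyl)phenyl]-2-hydroxy-2-[4-methoxy-2-(methoxymethoxy)phenyl]ethanone F3. Dess-Martin periodinane (NaHCO3, CH2Cl2), which leaves the olefin alone, would give the tris-MOM benzil 1-[2,4-bis(methoxymethoxy)-3-(3-methylbut-2-enyl)phenyl]-2-[4-methoxy-2-(methoxymethoxy)phenyl]ethane-1,2-dione F4. The acid treatment of step 9 would then release 19.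

**Step 3.**
- What may go wrong: lateral deprotonation at the benzylic, allylic CH2 of the prenyl group, which is flanked by two coordinating acetal oxygens, competing with ring lithiation; and proton transfer from the acidic CH2Cl of 6 to the aryllithium.
- Fallback (aryllithium by halogen-lithium exchange, its site fixed by a bromine atom): it sets out from 2 and comes back at 7. 2 would be brominated with N-bromosuccinimide (MeCN, 0 °C) to 1-bromo-2,4-bis(methoxymethoxy)benzene F5. LiN(iPr)2 (THF, −78 °C), which deprotonates and does not exchange bromine, would remove the hydrogen between the two acetal oxygens to give [3-bromo-2,6-bis(methoxymethoxy)phenyl]lithium F6. Alkylation with 3 (CuI cat.) would give 1-bromo-2,4-bis(methoxymethoxy)-3-(3-methylbut-2-enyl)benzene F7. Bromine-lithium exchange with n-BuLi at −78 °C is faster than any deprotonation and would deliver 7, which is acylated with 6 as in step 3.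

**Step 8.**
- What may go wrong: fragmentation of hydroperoxide 16 through a dioxetane, with cleavage of the C2-C3 bond, before the phosphite intercepts it; radical-chain oxidation at the prenyl CH2; and base-induced rearrangement of the open diketone tautomer.
- Fallback (two-electron oxygen transfer to a preformed enolate, with no dioxygen and no hydroperoxide): it sets out from 15 and comes back at 17. 15 would be deprotonated with KN(SiMe3)2 (THF, −78 °C) to potassium 2-[4-methoxy-2-(methoxymethoxy)phenyl]-6-(methoxymethoxy)-7-(3-methylbut-2-enyl)benzofuran-3-olate F8. F8 would be treated at −78 °C with 2-(phenylsulfonyl)-3-phenyloxaziridine, which hydroxylates enolates and does not epoxidise an isolated trisubstituted olefin at that temperature. Aqueous NH4Cl would give 17.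

**Steps 4 and 9.**
- What may go wrong: acid-catalysed addition of a flanking ring B phenol to the protonated prenyl olefin (closure to a 2,2-dimethylchroman), and in step 9 capture of released formaldehyde by the electron-rich rings.
- Fallback (aprotic silyl-transfer cleavage of the aryl acetals in place of Brønsted-acid solvolysis): for step 4 it sets out from 9 and comes back at 10. Me3SiOTf and 2,2′-bipyridyl (CH2Cl2, 0 °C → rt) would convert both aryl MOM ethers into trimethylsilyl ethers, giving 2-chloro-1-[3-(3-methylbut-2-enyl)-2,4-bis(trimethylsilyloxy)phenyl]ethanone F9. Water hydrolyses F9 to 10 at neutral pH, and NaOAc then closes the ring as before.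
- For step 9 the same fallback sets out from 17 and comes back at 18. The same reagent pair would give 2-(trimethylsilyloxy)-2-[4-methoxy-2-(trimethylsilyloxy)phenyl]-7-(3-methylbut-2-enyl)-6-(trimethylsilyloxy)benzofuran-3(2H)-one F10, which water would hydrolyse to 18 and hence 19.

## Further compounds

F1 | step 7 | [2,4-bis(methoxymethoxy)-3-(3-methylbut-2-enyl)phenyl]glyoxal | O=CC(=O)c1ccc(OCOC)c(CC=C(C)C)c1OCOC
F2 | step 7 | [4-methoxy-2-(methoxymethoxy)phenyl]magnesium bromide | COCOc1cc(OC)ccc1[Mg]Br
F3 | step 7 | 1-[2,4-bis(methoxymethoxy)-3-(3-methylbut-2-enyl)phenyl]-2-hydroxy-2-[4-methoxy-2-(methoxymethoxy)phenyl]ethanone (racemic) | O=C(C(O)c1ccc(OC)cc1OCOC)c1ccc(OCOC)c(CC=C(C)C)c1OCOC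
F4 | step 7 | 1-[2,4-bis(methoxymethoxy)-3-(3-methylbut-2-enyl)phenyl]-2-[4-methoxy-2-(methoxymethoxy)phenyl]ethane-1,2-dione | O=C(C(=O)c1ccc(OC)cc1OCOC)c1ccc(OCOC)c(CC=C(C)C)c1OCOC
F5 | step 3 | 1-bromo-2,4-bis(methoxymethoxy)benzene | COCOc1ccc(Br)c(OCOC)c1
F6 | step 3 | [3-bromo-2,6-bis(methoxymethoxy)phenyl]lithium | [Li]c1c(OCOC)ccc(Br)c1OCOC
F7 | step 3 | 1-bromo-2,4-bis(methoxymethoxy)-3-(3-methylbut-2-enyl)benzene | COCOc1ccc(Br)c(OCOC)c1CC=C(C)C
F8 | step 8 | potassium 2-[4-methoxy-2-(methoxymethoxy)phenyl]-6-(methoxymethoxy)-7-(3-methylbut-2-enyl)benzofuran-3-olate | [K+].[O-]c1c(-c2ccc(OC)cc2OCOC)oc2c1ccc(OCOC)c2CC=C(C)C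
F9 | step 4 | 2-chloro-1-[3-(3-methylbut-2-enyl)-2,4-bis(trimethylsilyloxy)phenyl]ethanone | O=C(CCl)c1ccc(O[Si](C)(C)C)c(CC=C(C)C)c1O[Si](C)(C)C
F10 | step 9 | 2-(trimethylsilyloxy)-2-[4-methoxy-2-(trimethylsilyloxy)phenyl]-7-(3-methylbut-2-enyl)-6-(trimethylsilyloxy)benzofuran-3(2H)-one (racemic) | O=C1c2ccc(O[Si](C)(C)C)c(CC=C(C)C)c2OC1(O[Si](C)(C)C)c1ccc(OC)cc1O[Si](C)(C)C
A1 | alternative 1 | methyl 2-acetyl-5-methylhex-4-enoate (racemic) | COC(=O)C(CC=C(C)C)C(C)=O
A2 | alternative 1 | 1-methoxy-2-(3-methylbut-2-enyl)-1,3-bis(trimethylsilyloxy)buta-1,3-diene (C1=C2 geometry not defined) | C=C(O[Si](C)(C)C)C(CC=C(C)C)=C(OC)O[Si](C)(C)C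
A3 | alternative 1 | 1-(tert-butyldimethylsilyloxy)-1-[4-methoxy-2-(methoxymethoxy)phenyl]but-3-yn-2-one (racemic) | C#CC(=O)C(O[Si](C)(C)C(C)(C)C)c1ccc(OC)cc1OCOC
A4 | alternative 1 | 2-(tert-butyldimethylsilyloxy)-1-[2,4-dihydroxy-3-(3-methylbut-2-enyl)phenyl]-2-[4-methoxy-2-(methoxymethoxy)phenyl]ethanone (racemic) | COc1ccc(C(O[Si](C)(C)C(C)(C)C)C(=O)c2ccc(O)c(CC=C(C)C)c2O)c(OCOC)c1
A5 | alternative 2 | 2-(3-methylbut-2-enyl)cyclohexane-1,3-dione | O=C1CCCC(=O)C1CC=C(C)C
A6 | alternative 2 | 3-(methoxymethoxy)-2-(3-methylbut-2-enyl)cyclohex-2-en-1-one | COCOC1=C(CC=C(C)C)C(=O)CCC1
A7 | alternative 2 | 2-(tert-butyldimethylsilyloxy)-1-(imidazol-1-yl)-2-[4-methoxy-2-(methoxymethoxy)phenyl]ethanone (racemic) | COCOc1cc(OC)ccc1C(O[Si](C)(C)C(C)(C)C)C(=O)n1ccnc1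
A8 | alternative 2 | 6-{2-(tert-butyldimethylsilyloxy)-2-[4-methoxy-2-(methoxymethoxy)phenyl]acetyl}-3-(methoxymethoxy)-2-(3-methylbut-2-enyl)cyclohex-2-en-1-one (diastereomer and enol mixture) | COCOC1=C(CC=C(C)C)C(=O)C(C(=O)C(O[Si](C)(C)C(C)(C)C)c2ccc(OC)cc2OCOC)CC1
A9 | alternative 3 | 1,3-dimethoxy-1-(trimethylsilyloxy)buta-1,3-diene (C1=C2 geometry not defined) | C=C(OC)C=C(OC)O[Si](C)(C)C
A10 | alternative 3 | 1-[2,4-bis(methoxymethoxy)-3-(3-methylbut-2-enyl)phenyl]-1-(tert-butyldimethylsilyloxy)but-3-yn-2-one (racemic) | C#CC(=O)C(O[Si](C)(C)C(C)(C)C)c1ccc(OCOC)c(CC=C(C)C)c1OCOC
A11 | alternative 3 | 2-[2,4-bis(methoxymethoxy)-3-(3-methylbut-2-enyl)phenyl]-2-(tert-butyldimethylsilyloxy)-1-(2-hydroxy-4-methoxyphenyl)ethanone (racemic) | COc1ccc(C(=O)C(O[Si](C)(C)C(C)(C)C)c2ccc(OCOC)c(CC=C(C)C)c2OCOC)c(O)c1
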